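Late in the runs the target stops moving, and that late level is the thing to watch in a repeat: red and amber, both at 40 °C, differ in charge and in precatalyst, yet both stand near 37.6% of their charge.

| setting | red | teal | amber | summer | autumn | noon |
|---|---|---|---|---|---|---|
| starting material | 0.11 M | 0.17 M | 0.079 M | 0.079 M | 0.079 M | 0.079 M |
| precatalyst | 0.64 mM | 0.64 mM | 0.32 mM | 0.64 mM | 0.64 mM | 0.64 mM |
| temperature | 40 °C | 73 °C | 40 °C | 85 °C | 55 °C | 25 °C |
| remark | run made earlier | run made earlier | run made earlier |  |  |  |
| time |  |  |  | 80 min | 80 min | 80 min |

| run | time / min | target / % |
|---|---|---|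
| red | 120 | 36 |
| red | 240 | 36 |
| red | 360 | 41 |
| red | 480 | 37 |
| teal | 10.0 | 82 |
| teal | 25.0 | 77 |
| teal | 50.0 | 82 |
| teal | 90.0 | 82 |
| amber | 40.0 | 36 |
| amber | 80.0 | 37 |
| amber | 180 | 41 |
| amber | 480 | 37 |

(each reading ± 2 percentage points)

* the flask with the highest amount of target, in percent of the starting material charged ("all alike" if they lie within 1.5 percentage points) (summer / autumn / noon / all alike)
* final target, as a percentage of the starting material charged, in summer
* final target, as a percentage of the starting material charged, in autumn
* final target, as a percentage of the starting material charged, in noon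

- what is said of target includes crystals
- crystals is a solid; its amount is given per volume of the solution
- the earlier runs were read with a standard deviation of 2 percentage points
- what may be going on: starting material + free catalyst <-> target + free catalyst; target + free catalyst <-> isomer of the product A + free catalyst; isomer of the product A <-> isomer of the product B; isomer of the product B + free catalyst <-> starting material + free catalyst; precatalyst -> free catalyst; crystals <-> target; 2 free catalyst -> spent catalyst

Two chemists take that level as thermodynamic control and write it as plateau odds, the fraction of the charge in target over the fraction elsewhere, which is 0.603 at 40 °C. They part over teal, which stands near 80.8%. The first chemist reads teal as a plain solution, with odds of 4.19. The second chemist recalls that the reading counts crystals too, and that teal's target is 3.32 times the load red held dissolved, so part of it may be solid. Supposing that solubility doesn't fall on heating, the lowest case has teal's solution holding just red's load, which is 24.3% of teal's charge, and that gives odds of 1.26.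

With the ceiling unknown, the second chemist takes the geometric middle of these two edges, 2.30, and from it the plateau heat, the gas constant times the rise in the logarithm of the plateau odds per step of reciprocal temperature 36.6 kJ mol⁻¹. Counted from 40 °C, this heat gives 77.9% for summer, 53.4% for autumn and 22.9% for noon, with summer above the other two.

The forecast sides with the first chemist, holding that “the equilibrium itself must shift towards target with temperature”, and names summer as the highest, with 88% there, 60% in autumn and 19% in noon.

The simulation gives summer as the highest, with 77.2% there, 53.8% in autumn and 23.7% in noon.

    starting material + free catalyst ⇌ target + free catalyst, rate k1*[starting material]*[free catalyst] forward; the back reaction follows from the equilibrium constant (K = 0.401, k = 44.6 L mol⁻¹ s⁻¹, Ea = 38.0 kJ mol⁻¹, ΔH = 33.0 kJ mol⁻¹)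
    target + free catalyst ⇌ isomer of the product A + free catalyst, rate k2*[free catalyst]*[target] forward; the back reaction follows from the equilibrium constant (K = 0.329, k = 1.24 L mol⁻¹ s⁻¹, Ea = 62.0 kJ mol⁻¹, ΔH = −46.0 kJ mol⁻¹)
    isomer of the product A ⇌ isomer of the product B (K = 1.20, k = 0.00887 s⁻¹, Ea = 81.0 kJ mol⁻¹, ΔH = −5.00 kJ mol⁻¹)
    isomer of the product B + free catalyst ⇌ starting material + free catalyst, rate k4*[free catalyst]*[isomer of the product B] forward; the back reaction follows from the equilibrium constant (k = 29.2 L mol⁻¹ s⁻¹, Ea = 53.0 kJ mol⁻¹)
    precatalyst → free catalyst (k = 1.45 × 10⁻⁴ s⁻¹, Ea = 89.0 kJ mol⁻¹)
    crystals ⇌ target, rate k6*(cs6 - [target]) while solid is left; crystals form when [target] > cs6 (solubility = 0.0730 M, k = 0.129 s⁻¹)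
    2 free catalyst → spent catalyst (k = 0.213 L mol⁻¹ s⁻¹, Ea = 55.0 kJ mol⁻¹)
    (constants at 25 °C)

Summer's 77.2% stands beside the 77.9% reckoned from the plateau heat of 36.6 kJ mol⁻¹, and its crystals are 0%. The ceiling on dissolved target is 42.9% of teal's charge, well under teal's reading, so a repeat at teal's charge should be watched for solid. Reading a flask as a plain solution holds while its target stays under that ceiling, as red's does at 56.7% of it.

For a flask like noon run at 50 °C, the plateau heat gives 48.2%, and the computed flask gives 48.8%.

(The readings are calculated on assumed constants, and the scatter is random.)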